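**Retrosynthetic overview**

- The target is traced back to one ene-4,7-dione that already holds C3, C3a and C8a. From it, the C4 alcohol comes from a 3-hydroxyl-directed reduction, the ester from acylation, and the C7 alcohol from a Luche reduction.
- The ene-dione comes from singlet-oxygen 1,4-dioxygenation of a C4=C5–C6=C7 diene. The C3 carbinol comes from isopropylcerium addition to a C3 ketone, and the C8a methyl from conjugate methylation of a C3a=C8a enone.
- That enone, 6-methyl-2,8-dihydroazulen-3(1H)-one, comes from an intramolecular Buchner reaction of the diazoketone of 3-(4-methylphenyl)propanoic acid. The five-membered ring closes first (carbene addition to the ipso–ortho bond), then the benzene ring is expanded by one carbon to the seven-membered ring, in the same operation.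
- Enabling feature: the seven-membered ring C3a–C4–C5–C6–C7–C8–C8a is a p-tolyl ring plus one carbon. C8a is the ipso carbon, C6 (with its CH3) the para carbon, and C3a the inserted carbene carbon. The C3 oxygen is the diazoketone carbonyl, and O-4/O-7 sit at the two ends of the diene left by the ring expansion.

Key step: step 2

Remark: locants are the azulene locants of the target, kept for all bicyclic compounds (C3 carbinol with isopropyl, C3a ring-fusion CH, C4 ester carbon, C5=C6(CH3), C7 carbinol, C8 CH2, C8a methyl-bearing carbon); a change of the C3a descriptor between compounds reflects CIP priorities only, not inversion.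

**Route**

Step 1
Reactants: 1 3-(4-methylphenyl)propanoic acid
Product: 3 1-diazo-4-(4-methylphenyl)butan-2-one, via acid chloride 2 (not isolated)
Conditions: (COCl)2, DMF (cat.), CH2Cl2, 0 °C to rt; concentrate; then CH2N2 (excess), Et2O, 0 °C
Reagents that add atoms: diazomethane, C=[N+]=[N-]
Why: Acylation of diazomethane by the acid chloride (first stage of an Arndt–Eistert sequence), with excess diazomethane scavenging HCl so that no chloromethyl ketone forms.

Step 2
Reactants: 3 1-diazo-4-(4-methylphenyl)butan-2-one
Product: 6 6-methyl-2,8-dihydroazulen-3(1H)-one, via norcaradiene 4 (not isolated), via cycloheptatriene 5 (not isolated)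
Conditions: Rh2(OAc)4 (0.5 mol %), CH2Cl2, reflux, slow addition of 3 at high dilution; then Et3N (cat.), rt
Reagents that add atoms: none
Why: Rh2(OAc)4 turns 3 into an electrophilic rhodium carbene that adds across the ipso–ortho bond of the p-tolyl ring to give norcaradiene 4, whose disrotatory 6π-electrocyclic opening cleaves the former arene bond and expands the benzene ring by one carbon to the cycloheptatriene of 5. This is the intramolecular Buchner reaction of 1-diazo-4-arylbutan-2-ones, a closely precedented reaction type. The five-membered ring is closed by [2+1] carbene addition at the ipso carbon through the three-atom tether, while the seven-membered ring is not closed but arises from the six-membered arene by insertion of the carbene carbon C3a. The only stereocenter formed (C3a–H of 5) is erased on purpose: Et3N deprotonates C3a and reprotonates C8, moving the double bond into conjugation to give the achiral trienone 6. The step needs chemoselectivity for arene addition over C–H insertion and carbene dimerisation, and regioselectivity between the two ortho bonds. The five-membered closure, the electron-rich arene, slow addition, the para methyl group (both ipso–ortho bonds are equivalent) and exclusion of acid (which would divert 5 to a 2-tetralone) should secure this.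

Step 3
Reactants: 6 6-methyl-2,8-dihydroazulen-3(1H)-one
Product: 8 (3aR,8aR)-6,8a-dimethyl-1,2,8,8a-tetrahydroazulen-3(3aH)-one, via aluminium trienolate 7 (not isolated)
Conditions: AlMe3, copper thiophene-2-carboxylate (monovalent copper, 5 mol %), chiral phosphoramidite ligand from 2,2'-biphenol and bis(1-phenylethyl)amine (10 mol %), Et2O, −30 °C; inverse quench into ice-cold pH 7 phosphate buffer; crude 8 used at once
Reagents that add atoms: trimethylaluminium, C[Al](C)C
Why: Proposed new method: copper-catalysed asymmetric conjugate addition of AlMe3 is established for β-substituted cyclopentenones and cyclohexenones without an α-substituent and is extended here to an α,β-disubstituted enone; methyl transfer to C8a should be feasible because the flat fused enone ties its substituents back and the resulting enolate is stabilised by conjugation with the C4–C7 diene, the ligand enantiomer being chosen by screening to give (8aR), and hydrolysis should then protonate trienolate 7 kinetically at the α-carbon C3a on the face opposite the adjacent angular methyl, giving the trans ring fusion (3aR).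

Step 4
Reactants: 8 (3aR,8aR)-6,8a-dimethyl-1,2,8,8a-tetrahydroazulen-3(3aH)-one
Product: 9 (3R,3aR,8aR)-6,8a-dimethyl-3-(propan-2-yl)-1,2,3,3a,8,8a-hexahydroazulen-3-ol
Conditions: iPrMgCl, anhydrous CeCl3, THF, −78 °C
Reagents that add atoms: isopropylmagnesium chloride, CC(C)[Mg]Cl
Why: Organocerium 1,2-addition, which suppresses enolisation and β-hydride reduction of the easily enolised β,γ-unsaturated ketone, should occur on the carbonyl face syn to H-3a and anti to the pseudoaxial 8a-methyl, placing the hydroxyl cis to that methyl (3R).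

Step 5
Reactants: 9 (3R,3aR,8aR)-6,8a-dimethyl-3-(propan-2-yl)-1,2,3,3a,8,8a-hexahydroazulen-3-ol
Product: 11 (3R,3aS,4S,7S,8aR)-6,8a-dimethyl-3-(propan-2-yl)-1,2,3,3a,4,7,8,8a-octahydroazulene-3,4,7-triol, via endoperoxide 10 (not isolated)
Conditions: O2, tetraphenylporphyrin (cat.), visible light, CH2Cl2, −20 °C; then Zn, AcOH, 0 °C
Reagents that add atoms: dioxygen, O=O
Why: [4+2] cycloaddition of singlet oxygen to the cisoid C4–C7 diene, expected on the face opposite the pseudoaxial 8a-methyl, followed by reductive O–O cleavage should give the cis-4,7-diol, and an adduct from the other face would converge in step 6.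

Step 6
Reactants: 11 (3R,3aS,4S,7S,8aR)-6,8a-dimethyl-3-(propan-2-yl)-1,2,3,3a,4,7,8,8a-octahydroazulene-3,4,7-triol
Product: 12 (3R,3aR,8aR)-3-hydroxy-6,8a-dimethyl-3-(propan-2-yl)-1,2,3,3a,8,8a-hexahydroazulene-4,7-dione
Conditions: Dess–Martin periodinane (2.5 equiv), CH2Cl2, 0 °C to rt
Reagents that add atoms: none
Why: Dess–Martin oxidation of both secondary allylic alcohols (the tertiary alcohol is inert) should give a single ene-dione whatever the diol configuration, and C3a, now α to a ketone, should stay trans because that isomer keeps C4 anti to the isopropyl group and allows a 3-OH···O=C4 hydrogen bond.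

Step 7
Reactants: 12 (3R,3aR,8aR)-3-hydroxy-6,8a-dimethyl-3-(propan-2-yl)-1,2,3,3a,8,8a-hexahydroazulene-4,7-dione
Product: 13 (3R,3aS,4S,8aR)-3,4-dihydroxy-6,8a-dimethyl-3-(propan-2-yl)-1,2,3,3a,4,8a-hexahydroazulen-7(8H)-one
Conditions: Me4NBH(OAc)3, MeCN/AcOH (1:1), −30 °C
Reagents that add atoms: none
Why: In this Evans–Saksena reduction the 3-hydroxyl should exchange onto boron and deliver hydride intramolecularly to the C4 carbonyl from its own face, giving the 1,3-anti diol (4S), while the C7 ketone, which has no β-hydroxyl, is not reduced by the triacetoxyborohydride.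

Step 8
Reactants: 13 (3R,3aS,4S,8aR)-3,4-dihydroxy-6,8a-dimethyl-3-(propan-2-yl)-1,2,3,3a,4,8a-hexahydroazulen-7(8H)-one; 14 4-methoxybenzoyl chloride
Product: 15 (3R,3aS,4S,8aR)-3-hydroxy-6,8a-dimethyl-7-oxo-3-(propan-2-yl)-1,2,3,3a,4,7,8,8a-octahydroazulen-4-yl 4-methoxybenzoate
Conditions: Et3N, DMAP (cat.), CH2Cl2, 0 °C to rt
Reagents that add atoms: 4-methoxybenzoyl chloride (14), COc1ccc(C(=O)Cl)cc1
Why: DMAP-catalysed acylation should take place only at the secondary allylic C4 hydroxyl, the tertiary C3 hydroxyl being too hindered to react.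

Step 9
Reactants: 15 (3R,3aS,4S,8aR)-3-hydroxy-6,8a-dimethyl-7-oxo-3-(propan-2-yl)-1,2,3,3a,4,7,8,8a-octahydroazulen-4-yl 4-methoxybenzoate
Product: 16 (3R,3aS,4S,7R,8aR)-3,7-dihydroxy-6,8a-dimethyl-3-(propan-2-yl)-1,2,3,3a,4,7,8,8a-octahydroazulen-4-yl 4-methoxybenzoate
Conditions: NaBH4, CeCl3·7H2O, MeOH, −78 °C
Reagents that add atoms: none
Why: Luche 1,2-reduction of the enone should deliver hydride to C7 on the face opposite the syn-axial 8a-methyl (1,3-related through C8), giving the 7R alcohol cis to that methyl, and the ester should survive.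

**Compound list**

1 | 3-(4-methylphenyl)propanoic acid | Cc1ccc(CCC(=O)O)cc1 | starting material
2 | 3-(4-methylphenyl)propanoyl chloride (not isolated) | Cc1ccc(CCC(=O)Cl)cc1 | intermediate
3 | 1-diazo-4-(4-methylphenyl)butan-2-one | Cc1ccc(CCC(=O)C=[N+]=[N-])cc1 | intermediate
4 | norcaradiene (racemic, not isolated): tricyclic ketone with a cyclopropane joining the carbene carbon to the former ipso and ortho carbons, diene in the six-membered ring | O=C1CCC23C=CC(C)=CC2C13 | intermediate
5 | 6-methyl-2,3a-dihydroazulen-3(1H)-one (racemic, not isolated) | O=C1CCC2=CC=C(C)C=CC12 | intermediate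
6 | 6-methyl-2,8-dihydroazulen-3(1H)-one | O=C1CCC2=C1C=CC(C)=CC2 | intermediate
7 | dimethylaluminium enolate of 8, (8aR)-configured C3-O-aluminium trienolate (not isolated) | C2=CC(C)=CC[C@@]3(C)CCC(O[Al](C)C)=C23 | intermediate
8 | (3aR,8aR)-6,8a-dimethyl-1,2,8,8a-tetrahydroazulen-3(3aH)-one (trans-fused) | C2=CC(C)=CC[C@@]3(C)CCC(=O)[C@H]23 | intermediate
9 | (3R,3aR,8aR)-6,8a-dimethyl-3-(propan-2-yl)-1,2,3,3a,8,8a-hexahydroazulen-3-ol | C2=CC(C)=CC[C@@]3(C)CC[C@@](O)(C(C)C)[C@H]23 | intermediate
10 | (3R,3aS,4S,7S,8aR)-4,7-epidioxy-6,8a-dimethyl-3-(propan-2-yl)-1,2,3,3a,4,7,8,8a-octahydroazulen-3-ol (endoperoxide, not isolated) | O4[C@H]2C=C(C)[C@@H](O4)C[C@@]3(C)CC[C@@](O)(C(C)C)[C@H]23 | intermediate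
11 | (3R,3aS,4S,7S,8aR)-6,8a-dimethyl-3-(propan-2-yl)-1,2,3,3a,4,7,8,8a-octahydroazulene-3,4,7-triol | O[C@H]2C=C(C)[C@@H](O)C[C@@]3(C)CC[C@@](O)(C(C)C)[C@H]23 | intermediate
12 | (3R,3aR,8aR)-3-hydroxy-6,8a-dimethyl-3-(propan-2-yl)-1,2,3,3a,8,8a-hexahydroazulene-4,7-dione | O=C2C=C(C)C(=O)C[C@@]3(C)CC[C@@](O)(C(C)C)[C@H]23 | intermediate
13 | (3R,3aS,4S,8aR)-3,4-dihydroxy-6,8a-dimethyl-3-(propan-2-yl)-1,2,3,3a,4,8a-hexahydroazulen-7(8H)-one | O[C@H]2C=C(C)C(=O)C[C@@]3(C)CC[C@@](O)(C(C)C)[C@H]23 | intermediate
14 | 4-methoxybenzoyl chloride | COc1ccc(C(=O)Cl)cc1 | starting material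
15 | (3R,3aS,4S,8aR)-3-hydroxy-6,8a-dimethyl-7-oxo-3-(propan-2-yl)-1,2,3,3a,4,7,8,8a-octahydroazulen-4-yl 4-methoxybenzoate | COc1ccc(C(=O)O[C@H]2C=C(C)C(=O)C[C@@]3(C)CC[C@@](O)(C(C)C)[C@H]23)cc1 | intermediate
16 | (3R,3aS,4S,7R,8aR)-3,7-dihydroxy-6,8a-dimethyl-3-(propan-2-yl)-1,2,3,3a,4,7,8,8a-octahydroazulen-4-yl 4-methoxybenzoate | COc1ccc(C(=O)O[C@H]2C=C(C)[C@H](O)C[C@@]3(C)CC[C@@](O)(C(C)C)[C@H]23)cc1 | target

Total step count: 9. Longest linear sequence: 9 steps (1 to 16).

**Steps most likely to fail**

1. Step 3 (proposed new method). Methyl transfer to the tetrasubstituted β-carbon may not take place, enantiofacial discrimination by the ligand may be poor, or the trienolate may be protonated at C5 or C7 or on the wrong face of C3a. The fallback uses known chemistry, sets out from 6 and comes back at 8. Corey–Bakshi–Shibata reduction of 6 with the (R)-2-methyl oxazaborolidine catalyst and catecholborane (toluene, −78 °C), in which the substituted enone carbon C3a acts as the large group, should give (S)-6-methyl-1,2,3,8-tetrahydroazulen-3-ol F1. Hydroxyl-directed Simmons–Smith cyclopropanation (Et2Zn, CH2I2, CH2Cl2, 0 °C) of the tetrasubstituted C3a=C8a bond should give the 3a,8a-methano-bridged cyclopropyl carbinol F2 with the methylene syn to the hydroxyl. Dess–Martin oxidation should give the cyclopropyl ketone F3. Li in liquid NH3/THF (−78 °C, 2.2 equiv) should cleave the exocyclic cyclopropane bond C3a–CH2, the one that overlaps with the carbonyl π system, to give the lithium trienolate F4 with the new 8a-methyl group. Kinetic protonation (solid NH4Cl, −78 °C) anti to that methyl returns 8.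

2. Step 4. The organometallic may enolise the doubly activated C3a–H, which isomerises the ketone to the conjugated dienone, or it may reduce the carbonyl by β-hydride transfer; facial selectivity is lost if C3a epimerises first. The fallback sets out from 8 and comes back at 11. The smaller sp2 nucleophile isopropenylmagnesium bromide with CeCl3 (THF, −78 °C), which has no β-hydride, should give (3S,3aR,8aR)-6,8a-dimethyl-3-(prop-1-en-2-yl)-1,2,3,3a,8,8a-hexahydroazulen-3-ol F5 (same spatial arrangement as 9). Photooxygenation as in step 5 should give the isopropenyl endoperoxide F6 (not isolated), since the diene adds singlet oxygen much faster than a 1,1-disubstituted alkene undergoes the ene reaction, and Zn/AcOH then gives the isopropenyl triol F7. Hydrogenation with RhCl(PPh3)3 (H2, benzene, rt), which saturates the 1,1-disubstituted alkene and leaves the trisubstituted ring alkene, should give 11.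

3. Step 7. The tertiary 3-hydroxyl may exchange too slowly onto boron, so that no reduction or an undirected or conjugate reduction of the ene-dione takes place, or the β-hydroxy ketone may epimerise at C3a or open by retro-aldol cleavage. The fallback sets out from 9 and comes back at 13, bypassing 11 and 12, and needs no new compound (entry F0). Endoperoxide 10 is generated as in step 5 and treated with Et3N (CH2Cl2, 0 °C) instead of Zn/AcOH. A Kornblum–DeLaMare rearrangement that removes the more accessible bridgehead hydrogen at C7 should give the C7 ketone and the C4 alkoxide, that is 13 directly, with the 4S configuration coming from the cycloaddition face.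

Further compounds
F1 | step 3 | (S)-6-methyl-1,2,3,8-tetrahydroazulen-3-ol | O[C@H]1CCC2=C1C=CC(C)=CC2
F2 | step 3 | 6-methyl-1,2,3,8-tetrahydro-3a,8a-methanoazulen-3-ol, (3S), cyclopropane methylene syn to the hydroxyl | O[C@H]1CC[C@]2(C3)CC=C(C)C=C[C@]123
F3 | step 3 | 6-methyl-1,2-dihydro-3a,8a-methanoazulen-3(8H)-one, same cyclopropane configuration as F2 | O=C1CC[C@]2(C3)CC=C(C)C=C[C@]123
F4 | step 3 | lithium (8aR)-6,8a-dimethyl-1,2,8,8a-tetrahydroazulen-3-olate (trienolate) | C2=CC(C)=CC[C@@]3(C)CCC([O-])=C23.[Li+]
F5 | step 4 | (3S,3aR,8aR)-6,8a-dimethyl-3-(prop-1-en-2-yl)-1,2,3,3a,8,8a-hexahydroazulen-3-ol | C2=CC(C)=CC[C@@]3(C)CC[C@@](O)(C(C)=C)[C@H]23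
F6 | step 4 | 4,7-endoperoxide of F5, peroxide bridge anti to the 8a-methyl group | O4[C@H]2C=C(C)[C@@H](O4)C[C@@]3(C)CC[C@@](O)(C(C)=C)[C@H]23
F7 | step 4 | 3-isopropenyl analogue of triol 11, 4,7-cis-diol anti to the 8a-methyl group | O[C@H]2C=C(C)[C@@H](O)C[C@@]3(C)CC[C@@](O)(C(C)=C)[C@H]23
F0 | step 7 | none | none
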